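The route rests on an intramolecular Diels–Alder disconnection of the methylcyclohexene ring. Its ring C=C(CH3), flanked by the allylic ring-fusion CH and by the CH2–CH2 pair, is the retron of a 2-methylbutadiene plus a vinyl group; the carbon that will carry CH3 and NHCHO in the other ring serves as a tether ketone that activates the vinyl group. In one operation the key step closes both six-membered rings of the cis-octalin and sets both ring-fusion stereocentres. Its precursor is an acyclic (E)-deca-1,7,9-trien-3-one that already carries the complete formamido-oxolane on its allylic stereocentre, made from geraniol by two reagent-controlled epoxidations.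

Key step: step 11

Remark: locants C1–C15 below are those of the biflorane skeleton of the target (C1 and C6 = ring-fusion carbons, C4=C5 = ring alkene, C7 = ring carbon bearing the oxolane, C10 = ring carbon bearing CH3/NHCHO, C11 and C14 = oxolane carbons, C15 = side-chain C(CH3)2N); it is assumed that a secondary formamide N–H can be carried through the organometallic steps at the cost of one extra equivalent of reagent.

Step 1
Reactants: 1 geraniol
Product: 2 [(2S,3S)-3-methyl-3-(4-methylpent-3-en-1-yl)oxiran-2-yl]methanol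
Conditions: Ti(OiPr)4 (5 mol%), L-(+)-diethyl tartrate (7 mol%), t-BuOOH, 4 Å MS, CH2Cl2, −20 °C
Reagents that add atoms: tert-butyl hydroperoxide CC(C)(C)OO
Why: Sharpless asymmetric epoxidation of the allylic alcohol, in which the L-(+)-tartrate catalyst should give the (2S,3S)-epoxide and thereby fix C11 directly and C7 after one inversion.

Step 2
Reactants: 2 [(2S,3S)-3-methyl-3-(4-methylpent-3-en-1-yl)oxiran-2-yl]methanol, 3 but-3-en-1-ylmagnesium bromide
Product: 4 (2R,3S)-2-(but-3-en-1-yl)-3,7-dimethyloct-6-ene-1,3-diol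
Conditions: 3 (3 equiv), CuI (10 mol%), THF, −40 → 0 °C; aq. NH4Cl
Reagents that add atoms: none
Why: Copper-catalysed SN2 opening of the 2,3-epoxy alcohol by the Grignard reagent at the less hindered C2, anti to the C–O bond, should set C7 by inversion and leave the tertiary C11–O bond untouched.

Step 3
Reactants: 4 (2R,3S)-2-(but-3-en-1-yl)-3,7-dimethyloct-6-ene-1,3-diol
Product: 6 (2R)-2-[(2S,5R)-5-(2-hydroxypropan-2-yl)-2-methyloxolan-2-yl]hex-5-en-1-ol, via epoxy diol 5 (not isolated)
Conditions: ent-Shi ketone (L-fructose-derived, 30 mol%), Oxone, K2CO3, Bu4NHSO4, MeCN/DMM/aq. buffer pH 10.5, 0 °C; then CSA (cat.), CH2Cl2, 0 °C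
Reagents that add atoms: potassium peroxymonosulfate (Oxone) [K+].[O-]S(=O)(=O)OO
Why: Shi asymmetric epoxidation should attack only the electron-rich trisubstituted alkene and give the (S)-epoxide under reagent control, and acid-catalysed 5-exo-tet epoxide opening by the tertiary hydroxyl with inversion then sets C14 as R.

Step 4
Reactants: 6 (2R)-2-[(2S,5R)-5-(2-hydroxypropan-2-yl)-2-methyloxolan-2-yl]hex-5-en-1-ol
Product: 8 (5R)-5-[(2S,5R)-5-(2-hydroxypropan-2-yl)-2-methyloxolan-2-yl]oxan-2-one, via lactol 7 (not isolated)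
Conditions: O3, NaOH (2.5 M in MeOH), CH2Cl2, −78 °C; then aq. HCl to pH 3, TsOH (cat.), PhMe, rt
Reagents that add atoms: ozone [O-][O+]=O
Why: Ozonolysis of the terminal alkene in methanolic NaOH (Marshall conditions) should give the aldehyde, which closes to the six-membered lactol whose alkoxide is oxidised by ozone to the δ-lactone, masking the primary alcohol and creating the C10 acyl carbon without touching a stereocentre.

Step 5
Reactants: 8 (5R)-5-[(2S,5R)-5-(2-hydroxypropan-2-yl)-2-methyloxolan-2-yl]oxan-2-one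
Product: 9 (5R)-5-[(2S,5R)-2-methyl-5-(prop-1-en-2-yl)oxolan-2-yl]oxan-2-one
Conditions: Burgess reagent, PhMe, 50 °C
Reagents that add atoms: none
Why: Burgess dehydration (syn-elimination) of the tertiary alcohol should remove one of the six methyl hydrogens in preference to the single ring C–H next to oxygen and give the isopropenyl group.

Step 6
Reactants: 9 (5R)-5-[(2S,5R)-2-methyl-5-(prop-1-en-2-yl)oxolan-2-yl]oxan-2-one
Product: 10 (5R)-5-[(2S,5R)-5-(2-azidopropan-2-yl)-2-methyloxolan-2-yl]oxan-2-one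
Conditions: Co(II)–salen catalyst (6 mol%), TsN3, PhSiH3, t-BuOOH (cat.), EtOH, rt
Reagents that add atoms: 4-methylbenzenesulfonyl azide Cc1ccc(cc1)S(=O)(=O)N=[N+]=[N-]
Why: Cobalt-hydride hydrogen-atom-transfer hydroazidation (Mukaiyama/Carreira type) should add Markovnikov through a tertiary radical, not a cation, so the oxolane cannot ring-expand.

Step 7
Reactants: 10 (5R)-5-[(2S,5R)-5-(2-azidopropan-2-yl)-2-methyloxolan-2-yl]oxan-2-one
Product: 12 N-{2-[(2R,5S)-5-methyl-5-[(3R)-6-oxooxan-3-yl]oxolan-2-yl]propan-2-yl}formamide, via amine 11 (not isolated)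
Conditions: H2 (1 atm), Pd/C, EtOAc, rt; filter; then acetic formic anhydride, THF, 0 °C
Reagents that add atoms: acetic formic anhydride CC(=O)OC=O
Why: Catalytic hydrogenolysis of the azide followed by N-formylation of the hindered amine with the mixed anhydride, whose formyl group is the more electrophilic acyl group.

Step 8
Reactants: 12 N-{2-[(2R,5S)-5-methyl-5-[(3R)-6-oxooxan-3-yl]oxolan-2-yl]propan-2-yl}formamide, 13 N,O-dimethylhydroxylamine hydrochloride
Product: 14 (4R)-4-[(2S,5R)-5-(2-formamidopropan-2-yl)-2-methyloxolan-2-yl]-5-hydroxy-N-methoxy-N-methylpentanamide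
Conditions: i-PrMgCl, THF, −20 → 0 °C
Reagents that add atoms: none
Why: Weinreb amide formation by aminolysis of the δ-lactone with the magnesium amide should open the ring, free the primary alcohol and give the acyl donor for the dienophile.

Step 9
Reactants: 14 (4R)-4-[(2S,5R)-5-(2-formamidopropan-2-yl)-2-methyloxolan-2-yl]-5-hydroxy-N-methoxy-N-methylpentanamide, 15 1-(triphenyl-λ5-phosphanylidene)propan-2-one
Product: 17 (4R,5E)-4-[(2S,5R)-5-(2-formamidopropan-2-yl)-2-methyloxolan-2-yl]-N-methoxy-N-methyl-7-oxooct-5-enamide, via aldehyde 16 (not isolated)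
Conditions: Dess–Martin periodinane, CH2Cl2, 0 °C → rt; then 15, rt → 40 °C
Reagents that add atoms: none
Why: Dess–Martin oxidation and in-flask Wittig olefination with the stabilised ylide should give the (E)-enone under near-neutral conditions that neither epimerise C7 nor open the β-alkoxy aldehyde.

Step 10
Reactants: 17 (4R,5E)-4-[(2S,5R)-5-(2-formamidopropan-2-yl)-2-methyloxolan-2-yl]-N-methoxy-N-methyl-7-oxooct-5-enamide
Product: 18 (4R,5E)-4-[(2S,5R)-5-(2-formamidopropan-2-yl)-2-methyloxolan-2-yl]-N-methoxy-N,7-dimethylocta-5,7-dienamide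
Conditions: Ph3PCH3Br, KHMDS, THF, −78 → 0 °C (3.5 equiv ylide)
Reagents that add atoms: methyltriphenylphosphonium bromide C[P+](c1ccccc1)(c1ccccc1)c1ccccc1.[Br-]
Why: Wittig methylenation of the enone carbonyl, which reacts faster than the Weinreb amide at or below 0 °C, should give the 2-methyl-1,3-diene with the (E)-alkene unchanged.

Step 11
Reactants: 18 (4R,5E)-4-[(2S,5R)-5-(2-formamidopropan-2-yl)-2-methyloxolan-2-yl]-N-methoxy-N,7-dimethylocta-5,7-dienamide, 19 vinylmagnesium bromide
Product: 21 N-{2-[(2R,5S)-5-methyl-5-[(1R,4aS,8aS)-7-methyl-4-oxo-1,2,3,4,4a,5,6,8a-octahydronaphthalen-1-yl]oxolan-2-yl]propan-2-yl}formamide, via trienone 20 (not isolated)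
Conditions: 19 (3 equiv), THF, −78 → 0 °C; cold 1 M HCl quench, extract; then PhMe, BHT (cat.), 23 → 45 °C
Reagents that add atoms: none
Why: Vinylmagnesium bromide acylation of the Weinreb amide (stable magnesium chelate, no over-addition) gives on acidic quench the deca-1,7,9-trien-3-one 20, which cyclises by a concerted, thermally allowed [4π+2π] cycloaddition, a type-1 intramolecular Diels–Alder reaction of a tether-activated vinyl ketone as known for 6-alkyl-deca-1,7,9-trien-3-ones that give cis-octalones of the muurolane and kalihinane series. The cyclohexene ring (C1–C6) is closed by both new σ-bonds, C2–C3 and C1–C6, in the suprafacial [4+2] mode, and the cyclohexanone ring (C1, C6–C10) is closed by the C1–C6 bond alone, the four-atom tether C7–C10 making it the fused six-membered ring. C1 and C6 are set relative to each other by the endo transition state, in which the tether carbonyl C10=O lies under the (E)-diene, and this gives the cis ring fusion. Their sense relative to C7 is set by the allylic stereocentre itself: in the boat-like tether conformation the quaternary oxolane carbon stands perpendicular to the diene on the face away from the dienophile, so H6 ends up trans to H7. The step needs endo over exo selectivity, secured by conjugation of the dienophile with the in-chain ketone, and π-facial selectivity, secured by the size of the C7 substituent; regiochemistry is fixed by the tether, and the trisubstituted C4=C5 bond appears where the target has it.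

Step 12
Reactants: 21 N-{2-[(2R,5S)-5-methyl-5-[(1R,4aS,8aS)-7-methyl-4-oxo-1,2,3,4,4a,5,6,8a-octahydronaphthalen-1-yl]oxolan-2-yl]propan-2-yl}formamide, 22 (R)-2-methylpropane-2-sulfinamide
Product: 23 N-[(R)-tert-butanesulfinyl] ketimine of 21 at C10 (sulfinyl group anti to the ring-fusion carbon C1)
Conditions: Ti(OEt)4, THF, 60 °C
Reagents that add atoms: none
Why: Titanium-mediated condensation to the Ellman N-sulfinyl ketimine, in which the sulfinyl group should settle anti to the more hindered α-carbon C1.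

Step 13
Reactants: 23 N-[(R)-tert-butanesulfinyl] ketimine of 21 at C10
Product: 24 (R)-N-{(1R,4R,4aR,8aS)-4-[(2S,5R)-5-(2-formamidopropan-2-yl)-2-methyloxolan-2-yl]-1,6-dimethyl-1,2,3,4,4a,7,8,8a-octahydronaphthalen-1-yl}-2-methylpropane-2-sulfinamide
Conditions: AlMe3, PhMe, −78 °C; then MeLi, −78 °C
Reagents that add atoms: methyllithium [Li]C
Why: Ellman 1,2-addition of methyllithium to the AlMe3-activated N-sulfinyl ketimine, where axial attack on the convex face of the cis-octalin and the cyclic chelate of the (R)-sulfinyl group point to the same face, should set C10 with CH3 cis to the ring-fusion hydrogens and nitrogen equatorial.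

Step 14
Reactants: 24 (R)-N-{(1R,4R,4aR,8aS)-4-[(2S,5R)-5-(2-formamidopropan-2-yl)-2-methyloxolan-2-yl]-1,6-dimethyl-1,2,3,4,4a,7,8,8a-octahydronaphthalen-1-yl}-2-methylpropane-2-sulfinamide
Product: 26 N-{2-[(2R,5S)-5-[(1R,4R,4aS,8aR)-4-formamido-4,7-dimethyl-1,2,3,4,4a,5,6,8a-octahydronaphthalen-1-yl]-5-methyloxolan-2-yl]propan-2-yl}formamide (target), via amine hydrochloride 25 (not isolated)
Conditions: HCl (4 M in dioxane), MeOH, 0 °C; concentrate; then acetic formic anhydride, Et3N, CH2Cl2, 0 °C → rt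
Reagents that add atoms: acetic formic anhydride CC(=O)OC=O
Why: Acidic methanolysis of the sulfinamide N–S bond followed by N-formylation of the tertiary-alkyl amine, with no stereocentre involved.

Compound list
1 | geraniol, (2E)-3,7-dimethylocta-2,6-dien-1-ol | CC(C)=CCC/C(C)=C/CO | starting material
2 | [(2S,3S)-3-methyl-3-(4-methylpent-3-en-1-yl)oxiran-2-yl]methanol | OC[C@@H]1O[C@@]1(C)CCC=C(C)C | intermediate
3 | but-3-en-1-ylmagnesium bromide | C=CCC[Mg]Br | starting material
4 | (2R,3S)-2-(but-3-en-1-yl)-3,7-dimethyloct-6-ene-1,3-diol | OC[C@H]([C@](O)(C)CCC=C(C)C)CCC=C | intermediate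
5 | (2R,3S)-2-(but-3-en-1-yl)-5-[(2S)-3,3-dimethyloxiran-2-yl]-3-methylpentane-1,3-diol | OC[C@H]([C@](O)(C)CC[C@@H]1OC1(C)C)CCC=C | intermediate
6 | (2R)-2-[(2S,5R)-5-(2-hydroxypropan-2-yl)-2-methyloxolan-2-yl]hex-5-en-1-ol | OC[C@H]([C@]1(C)CC[C@H](C(C)(C)O)O1)CCC=C | intermediate
7 | (5R)-5-[(2S,5R)-5-(2-hydroxypropan-2-yl)-2-methyloxolan-2-yl]oxan-2-ol (lactol, anomer mixture) | OC1CC[C@H](CO1)[C@]2(C)CC[C@H](C(C)(C)O)O2 | intermediate
8 | (5R)-5-[(2S,5R)-5-(2-hydroxypropan-2-yl)-2-methyloxolan-2-yl]oxan-2-one | O=C1CC[C@H](CO1)[C@]2(C)CC[C@H](C(C)(C)O)O2 | intermediate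
9 | (5R)-5-[(2S,5R)-2-methyl-5-(prop-1-en-2-yl)oxolan-2-yl]oxan-2-one | O=C1CC[C@H](CO1)[C@]2(C)CC[C@H](C(C)=C)O2 | intermediate
10 | (5R)-5-[(2S,5R)-5-(2-azidopropan-2-yl)-2-methyloxolan-2-yl]oxan-2-one | O=C1CC[C@H](CO1)[C@]2(C)CC[C@H](C(C)(C)N=[N+]=[N-])O2 | intermediate
11 | (5R)-5-[(2S,5R)-5-(2-aminopropan-2-yl)-2-methyloxolan-2-yl]oxan-2-one | O=C1CC[C@H](CO1)[C@]2(C)CC[C@H](C(C)(C)N)O2 | intermediate
12 | N-{2-[(2R,5S)-5-methyl-5-[(3R)-6-oxooxan-3-yl]oxolan-2-yl]propan-2-yl}formamide | O=C1CC[C@H](CO1)[C@]2(C)CC[C@H](C(C)(C)NC=O)O2 | intermediate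
13 | N,O-dimethylhydroxylamine hydrochloride | CNOC.Cl | starting material
14 | (4R)-4-[(2S,5R)-5-(2-formamidopropan-2-yl)-2-methyloxolan-2-yl]-5-hydroxy-N-methoxy-N-methylpentanamide | OC[C@@H](CCC(=O)N(C)OC)[C@]1(C)CC[C@H](C(C)(C)NC=O)O1 | intermediate
15 | 1-(triphenyl-λ5-phosphanylidene)propan-2-one | CC(=O)C=P(c1ccccc1)(c1ccccc1)c1ccccc1 | starting material
16 | (4S)-4-[(2S,5R)-5-(2-formamidopropan-2-yl)-2-methyloxolan-2-yl]-N-methoxy-N-methyl-5-oxopentanamide | O=C[C@@H](CCC(=O)N(C)OC)[C@]1(C)CC[C@H](C(C)(C)NC=O)O1 | intermediate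
17 | (4R,5E)-4-[(2S,5R)-5-(2-formamidopropan-2-yl)-2-methyloxolan-2-yl]-N-methoxy-N-methyl-7-oxooct-5-enamide | CC(=O)/C=C/[C@@H](CCC(=O)N(C)OC)[C@]1(C)CC[C@H](C(C)(C)NC=O)O1 | intermediate
18 | (4R,5E)-4-[(2S,5R)-5-(2-formamidopropan-2-yl)-2-methyloxolan-2-yl]-N-methoxy-N,7-dimethylocta-5,7-dienamide | C=C(C)/C=C/[C@@H](CCC(=O)N(C)OC)[C@]1(C)CC[C@H](C(C)(C)NC=O)O1 | intermediate
19 | vinylmagnesium bromide | C=C[Mg]Br | starting material
20 | N-{2-[(2R,5S)-5-methyl-5-[(3E,5R)-2-methyl-8-oxodeca-1,3,9-trien-5-yl]oxolan-2-yl]propan-2-yl}formamide | C=C(C)/C=C/[C@@H](CCC(=O)C=C)[C@]1(C)CC[C@H](C(C)(C)NC=O)O1 | intermediate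
21 | N-{2-[(2R,5S)-5-methyl-5-[(1R,4aS,8aS)-7-methyl-4-oxo-1,2,3,4,4a,5,6,8a-octahydronaphthalen-1-yl]oxolan-2-yl]propan-2-yl}formamide (cis-fused) | CC1=C[C@H]2[C@H]([C@]3(C)CC[C@H](C(C)(C)NC=O)O3)CCC(=O)[C@H]2CC1 | intermediate
22 | (R)-2-methylpropane-2-sulfinamide | CC(C)(C)[S@@](=O)N | starting material
23 | N-[(R)-tert-butanesulfinyl] ketimine of 21 at C10, sulfinyl anti to the ring-fusion carbon | CC1=C[C@H]2[C@H]([C@]3(C)CC[C@H](C(C)(C)NC=O)O3)CC/C(=N\[S@](=O)C(C)(C)C)[C@H]2CC1 | intermediate
24 | (R)-N-{(1R,4R,4aR,8aS)-4-[(2S,5R)-5-(2-formamidopropan-2-yl)-2-methyloxolan-2-yl]-1,6-dimethyl-1,2,3,4,4a,7,8,8a-octahydronaphthalen-1-yl}-2-methylpropane-2-sulfinamide | CC1=C[C@H]2[C@H]([C@]3(C)CC[C@H](C(C)(C)NC=O)O3)CC[C@@](C)(N[S@](=O)C(C)(C)C)[C@H]2CC1 | intermediate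
25 | N-{2-[(2R,5S)-5-[(1R,4R,4aS,8aR)-4-amino-4,7-dimethyl-1,2,3,4,4a,5,6,8a-octahydronaphthalen-1-yl]-5-methyloxolan-2-yl]propan-2-yl}formamide hydrochloride | CC1=C[C@H]2[C@H]([C@]3(C)CC[C@H](C(C)(C)NC=O)O3)CC[C@@](C)(N)[C@H]2CC1.Cl | intermediate
26 | N-{2-[(2R,5S)-5-[(1R,4R,4aS,8aR)-4-formamido-4,7-dimethyl-1,2,3,4,4a,5,6,8a-octahydronaphthalen-1-yl]-5-methyloxolan-2-yl]propan-2-yl}formamide | CC1=C[C@H]2[C@H]([C@]3(C)CC[C@H](C(C)(C)NC=O)O3)CC[C@@](C)(NC=O)[C@H]2CC1 | target

Total step count: 14. Longest linear sequence: 14 steps, from geraniol.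

Steps most likely to fail

Step 11. The liberated N,O-dimethylhydroxylamine or a second equivalent of Grignard reagent may add to the vinyl ketone in conjugate fashion before it cyclises, the enone may polymerise, and endo or π-facial selectivity may erode in the thermal cycloaddition. The fallback sets out from 18 and comes back at 21. DIBAL-H reduction of the Weinreb amide at −78 °C would give the aldehyde F1, and addition of vinylmagnesium bromide the allylic alcohol F2 (carbinol epimers, both usable). Dess–Martin oxidation in CH2Cl2 would then release trienone 20 with no amine or base present. It would be cyclised in the same flask with Me2AlCl at −78 → −20 °C, where coordination to the tether ketone strengthens the endo preference, to give 21.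

Step 12. Condensation at the hindered α-branched ketone may be slow, and the ring-fusion centre C1 may epimerise through the aza-enolate (cis to trans octalin); in step 13 α-deprotonation may compete with addition. The fallback sets out from 18 and comes back at 26; it builds the nitrogen centre before ring closure, where no α-stereocentre can be lost. MeMgBr would convert 18 into the methyl ketone F3, and condensation with 22/Ti(OEt)4 would give the N-sulfinyl ketimine F4. Vinylmagnesium bromide in CH2Cl2 at −48 °C would add through the Ellman chelate to give the sulfinamide F5, with the quaternary centre set by the auxiliary. HCl/MeOH would give the amine hydrochloride F6 and acetic formic anhydride the bis-formamide triene F7. Thermal intramolecular Diels–Alder reaction of F7 (PhMe, 180 °C, BHT, sealed tube) would then give 26 directly, with lower endo selectivity expected for the unactivated vinyl group and a separation of ring-fusion isomers.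

Step 6. Azide transfer to the hindered tertiary radical beside the ring oxygen may be slow, so that simple reduction of the alkene competes. The fallback sets out from 9 and comes back at 11. Manganese-catalysed hydrohydrazination (Mn(dpm)3, PhSiH3, di-tert-butyl azodicarboxylate, i-PrOH) would trap the same radical with a faster acceptor to give the di-Boc hydrazine F8. TFA would remove both Boc groups to give the hydrazine F9, and Raney nickel/H2 would cleave the N–N bond to amine 11, which is formylated as in step 7.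

Further compounds
F1 | step 11 | N-{2-[(2R,5S)-5-methyl-5-[(3E,5R)-2-methyl-8-oxoocta-1,3-dien-5-yl]oxolan-2-yl]propan-2-yl}formamide (aldehyde) | C=C(C)/C=C/[C@@H](CCC=O)[C@]1(C)CC[C@H](C(C)(C)NC=O)O1
F2 | step 11 | N-{2-[(2R,5S)-5-[(3E,5R)-8-hydroxy-2-methyldeca-1,3,9-trien-5-yl]-5-methyloxolan-2-yl]propan-2-yl}formamide (allylic alcohol, carbinol epimers) | C=C(C)/C=C/[C@@H](CCC(O)C=C)[C@]1(C)CC[C@H](C(C)(C)NC=O)O1
F3 | step 12 | N-{2-[(2R,5S)-5-methyl-5-[(3E,5R)-2-methyl-8-oxonona-1,3-dien-5-yl]oxolan-2-yl]propan-2-yl}formamide (methyl ketone) | C=C(C)/C=C/[C@@H](CCC(C)=O)[C@]1(C)CC[C@H](C(C)(C)NC=O)O1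
F4 | step 12 | N-[(R)-tert-butanesulfinyl] ketimine of F3, sulfinyl anti to the chain | C=C(C)/C=C/[C@@H](CC/C(C)=N/[S@](=O)C(C)(C)C)[C@]1(C)CC[C@H](C(C)(C)NC=O)O1
F5 | step 12 | (R)-tert-butanesulfinamide of the (3R)-3-methyl-1,7,9-decatrien-3-amine carrying the oxolane at C6 | C=C(C)/C=C/[C@@H](CC[C@@](C)(N[S@](=O)C(C)(C)C)C=C)[C@]1(C)CC[C@H](C(C)(C)NC=O)O1
F6 | step 12 | free amine of F5 as hydrochloride | C=C(C)/C=C/[C@@H](CC[C@@](C)(N)C=C)[C@]1(C)CC[C@H](C(C)(C)NC=O)O1.Cl
F7 | step 12 | N-{2-[(2R,5S)-5-[(3E,5R,8R)-8-formamido-2,8-dimethyldeca-1,3,9-trien-5-yl]-5-methyloxolan-2-yl]propan-2-yl}formamide (bis-formamide triene) | C=C(C)/C=C/[C@@H](CC[C@@](C)(NC=O)C=C)[C@]1(C)CC[C@H](C(C)(C)NC=O)O1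
F8 | step 6 | di-tert-butyl 1-{2-[(2R,5S)-5-methyl-5-[(3R)-6-oxooxan-3-yl]oxolan-2-yl]propan-2-yl}hydrazine-1,2-dicarboxylate | O=C1CC[C@H](CO1)[C@]2(C)CC[C@H](C(C)(C)N(NC(=O)OC(C)(C)C)C(=O)OC(C)(C)C)O2
F9 | step 6 | (5R)-5-[(2S,5R)-5-(2-hydrazinylpropan-2-yl)-2-methyloxolan-2-yl]oxan-2-one | O=C1CC[C@H](CO1)[C@]2(C)CC[C@H](C(C)(C)NN)O2
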